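## Retrosynthetic overview

1. Numbering used throughout: C1 = quaternary carbinol carbon carrying C7H2OBz, C2 = CH(OAc), C3 = CH(OBz), C4=C5 = ring alkene, C6 = CH(OH). The strategy rests on the C3–O / C4=C5 / C6–O ene-1,4-dioxygen array of the cyclohexene ring, which lies directly beside the trans C1(OH)/C2(OAc) glycol.
2. C6 carbinol ⇒ C6 enone (hydride steered by C1–OH) ⇒ cis C3,C6-ene-diol ⇒ O–O bridge from C3 to C6 (2,3-dioxabicyclo[2.2.2]oct-5-ene) ⇒ singlet O2 + C3=C4–C5=C6 diene.
3. Diene ⇒ C4,C5-dibromide ⇒ trans hydroxy acetate ⇒ C1/C2 oxirane (Sharpless) ⇒ cyclohexa-1,4-dienylmethanol ⇒ butadiene + methyl propiolate.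
4. Ring order: carbocycle (Diels–Alder); oxirane (made, then opened); 1,2-dioxine ring (closed in the key step, cut at O–O one step later); a temporary O1/O6 dioxolane (put on, taken off). Only the cyclohexene survives.

Key step: step 8

Remark (assumption): bromine addition in step 6 may give either or both trans-4,5-dibromides. Compound 9 is drawn with C4–Br on the acetate face and C5–Br on the C1–OH face. In 10 the loss of H3/Br4 is drawn first. Both C–Br centres vanish in step 7, so neither choice affects the route.

## Route

Step 1
Reactants: 1 buta-1,3-diene; 2 methyl propiolate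
Product: 3 methyl cyclohexa-1,4-diene-1-carboxylate
Conditions: 1 (3 equiv), toluene, 2,6-di-tert-butyl-4-methylphenol (cat.), sealed steel vessel, 120 °C
Reagents that add atoms: none
Why: The thermal Diels–Alder [4+2] cycloaddition of the diene with the ester-activated alkyne closes the carbocycle and leaves a skipped 1,4-diene whose conjugated C1=C2 and isolated C4=C5 alkenes are already differentiated; no stereocentre forms, and the radical inhibitor with exclusion of air holds back polymerisation and aromatisation.

Step 2
Reactants: 3 methyl cyclohexa-1,4-diene-1-carboxylate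
Product: 4 cyclohexa-1,4-dien-1-ylmethanol
Conditions: i-Bu2AlH (2.2 equiv), CH2Cl2, −78 to 0 °C; aq. KNaC4H4O6
Reagents that add atoms: none
Why: Two hydride transfers from i-Bu2AlH (1,2-reduction of an unsaturated ester) should give the allylic alcohol without conjugate reduction or isomerisation of the skipped diene, and no stereocentre is involved.

Step 3
Reactants: 4 cyclohexa-1,4-dien-1-ylmethanol
Product: 5 [(1R,6R)-7-oxabicyclo[4.1.0]hept-3-en-1-yl]methanol (C1/C2 oxirane)
Conditions: Ti(OiPr)4 (10 mol %), D-(−)-diethyl tartrate (12 mol %), anhydrous t-BuOOH (1.5 equiv), 4 Å molecular sieves, CH2Cl2, −20 °C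
Reagents that add atoms: tert-butyl hydroperoxide, CC(C)(C)OO
Why: In the Sharpless asymmetric epoxidation only the alkene whose allylic alkoxide is bound to the titanium tartrate peroxide complex (C1=C2) receives oxygen, the remote C4=C5 alkene being inert to this system, and D-(−)-tartrate, the antipode of the L-(+) ester that turns 1-cyclohexenylmethanols into (S,S)-epoxides, sets C1 and C2 together as the (R,R)-oxirane.

Step 4
Reactants: 5 [(1R,6R)-7-oxabicyclo[4.1.0]hept-3-en-1-yl]methanol
Product: 6 (1S,6R)-6-hydroxy-6-(hydroxymethyl)cyclohex-3-en-1-yl acetate (C2–OAc trans to C1–OH, C7–OH free)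
Conditions: Ti(OiPr)4 (1.5 equiv), AcOH (2 equiv), CH2Cl2, 0 °C to rt; aq. tartaric acid work-up, product used at once
Reagents that add atoms: acetic acid, CC(=O)O
Why: In this titanium-mediated regioselective opening of a 2,3-epoxy alcohol, 5 chelates titanium through its C7 alkoxide and the oxirane oxygen, the electron-withdrawing C7–O–Ti arm and the full substitution at C1 hold back bond breaking there, and acetate should enter at the secondary C2 by SN2 from the face opposite the oxirane oxygen (trans-diaxial, Fürst–Plattner), inverting C2 from R to S and keeping the C1–O bond.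

Step 5
Reactants: 6 (1S,6R)-6-hydroxy-6-(hydroxymethyl)cyclohex-3-en-1-yl acetate; 7 benzoyl chloride
Product: 8 [(1R,6S)-6-acetoxy-1-hydroxycyclohex-3-en-1-yl]methyl benzoate
Conditions: 7 (1.05 equiv), pyridine, CH2Cl2, −40 to −20 °C
Reagents that add atoms: benzoyl chloride (compound 7), O=C(Cl)c1ccccc1
Why: In this chemoselective O-acylation the unhindered primary C7–OH reacts far faster than the tertiary C1–OH, the low temperature and the absence of a stronger base leave the C2 acetate in place, and no stereocentre is touched.

Step 6
Reactants: 8 [(1R,6S)-6-acetoxy-1-hydroxycyclohex-3-en-1-yl]methyl benzoate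
Product: 9 [(1R,2S,4R,5R)-2-acetoxy-4,5-dibromo-1-hydroxycyclohexyl]methyl benzoate (trans dibromide)
Conditions: Br2 (1.0 equiv), Et4NBr (1 equiv), CH2Cl2, −78 °C
Reagents that add atoms: bromine, BrBr
Why: Bromine adds anti to the only alkene through a bromonium ion, the added bromide keeps external bromide abundant so that it rather than the C1 hydroxyl or an ester carbonyl opens the bromonium ion, and the two new C–Br centres are erased in the next step.

Step 7
Reactants: 9 [(1R,2S,4R,5R)-2-acetoxy-4,5-dibromo-1-hydroxycyclohexyl]methyl benzoate
Product: 11 [(1R,6S)-6-acetoxy-1-hydroxycyclohexa-2,4-dien-1-yl]methyl benzoate (C3=C4–C5=C6 diene), via allylic monobromide 10 (not isolated)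
Conditions: DBU (4 equiv), THF, 0 °C to rt; filtration through Et3N-deactivated SiO2, used promptly
Reagents that add atoms: none
Why: This double dehydrobromination is two consecutive anti-periplanar E2 eliminations in which only H3 and H6 are anti to a C–Br bond in the diaxial dibromide, so HBr is lost outwards to the conjugated diene rather than to a vinyl bromide, while the non-nucleophilic amidine spares the esters, the non-acidic medium prevents dehydrative aromatisation, and C1 and C2 stay untouched.

Step 8
Reactants: 11 [(1R,6S)-6-acetoxy-1-hydroxycyclohexa-2,4-dien-1-yl]methyl benzoate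
Product: 12 [(1S,4R,7R,8S)-8-acetoxy-7-hydroxy-2,3-dioxabicyclo[2.2.2]oct-5-en-7-yl]methyl benzoate (O–O bridge from C3 to C6 on the C1–OH face; 1R,2S,3R,6S in route numbering)
Conditions: O2, 5,10,15,20-tetraphenylporphyrin (1 mol %), white LED, CH2Cl2, −30 °C
Reagents that add atoms: dioxygen, O=O
Why: The photoexcited porphyrin passes its triplet energy to O2, and the singlet oxygen so formed acts as a two-atom dienophile that adds in a concerted suprafacial [4+2] cycloaddition to the termini C3 and C6 of the ring-locked s-cis diene, making the C3–O and C6–O bonds together and leaving the alkene at C4=C5. The closest known reaction type is the dye-sensitised photooxygenation of 5,6-dioxygenated cyclohexa-1,3-dienes that leads to conduritol-type ene-diols. The one new ring, the six-membered 1,2-dioxine (C3–O–O–C6–C5=C4) of the 2,3-dioxabicyclo[2.2.2]oct-5-ene, is closed by cycloaddition and not by cyclisation of a chain. Suprafacial addition forces the oxygens at the new centres C3 and C6 onto one common face, and C1 and C2 decide which face: one side of the ring shows only the C1 hydroxyl and the C2 hydrogen, the other is covered by the C7H2OBz arm and the C2 acetate, so 3R and 6S should result. The free tertiary hydroxyl should reinforce this steric bias by hydrogen bonding to the incoming oxygen, an effect that is strongest in a non-protic solvent. The step also needs periselectivity over the ene reaction, which the cisoid cyclohexadiene secures because [4+2] addition is its faster channel, and the low temperature protects both the acid-labile dienol and the peroxide.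

Step 9
Reactants: 12 endoperoxide
Product: 13 [(1S,2S,5R,6S)-6-acetoxy-1,2,5-trihydroxycyclohex-3-en-1-yl]methyl benzoate (C1, C3 and C6 hydroxyls all on one face)
Conditions: thiourea (2 equiv), MeOH/CH2Cl2, 0 °C to rt
Reagents that add atoms: none
Why: In the thiourea reduction of a bicyclic endoperoxide the nucleophilic sulfur cleaves only the weak O–O bond, so both C–O bonds and the configurations at C3 and C6 are kept and the cis-2-ene-1,4-diol results under neutral conditions that spare the alkene and esters and give acyl migration little chance.

Step 10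
Reactants: 13 triol
Product: 14 O1,O6-isopropylidene acetal of 13 (cis-fused 2,2-dimethyl-1,3-dioxolane on C1/C6, C3–OH free)
Conditions: Me2C(OMe)2 (5 equiv), pyridinium p-toluenesulfonate (5 mol %), acetone, rt
Reagents that add atoms: 2,2-dimethoxypropane, COC(C)(C)OC
Why: In this acid-catalysed transacetalisation only O1 and O6 are cis-vicinal and can close the five-membered dioxolane that acetone acetals strongly prefer, whereas an O1/O3 acetal would be a bridged dioxane with a methyl group forced over the ring; this preference is why the acetal is chosen over a cyclic boronate, which accepts a six-membered O1–B–O3 bridge and would then expose the wrong hydroxyl.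

Step 11
Reactants: 14 acetonide alcohol; 7 benzoyl chloride
Product: 15 C3-benzoate of 14
Conditions: 7 (1.5 equiv), pyridine, 4-(dimethylamino)pyridine (5 mol %), CH2Cl2, 0 °C to rt
Reagents that add atoms: benzoyl chloride (compound 7), O=C(Cl)c1ccccc1
Why: The 4-(dimethylamino)pyridine-catalysed O-benzoylation meets only one free hydroxyl, the allylic C3–OH, and proceeds with retention because only the O–H bond is broken.

Step 12
Reactants: 15 acetonide dibenzoate
Product: 16 [(1S,2S,5R,6S)-6-acetoxy-5-(benzoyloxy)-1,2-dihydroxycyclohex-3-en-1-yl]methyl benzoate (6-epimer of the target, cis C1/C6 diol)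
Conditions: CF3CO2H/H2O (9:1), CH2Cl2, 0 °C
Reagents that add atoms: none
Why: In this acid-catalysed acetal hydrolysis bond cleavage takes place at the acetal carbon and not at C1 or C6, so both configurations are kept, and short exposure to cold aqueous acid should leave the acetate, both benzoates and the allylic C3–O bond intact.

Step 13
Reactants: 16 cis diol
Product: 17 [(1R,5R,6S)-6-acetoxy-5-(benzoyloxy)-1-hydroxy-2-oxocyclohex-3-en-1-yl]methyl benzoate (C6 enone, tertiary ketol)
Conditions: 2-iodoxybenzoic acid (1.5 equiv), DMSO, rt
Reagents that add atoms: none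
Why: Oxidation with 2-iodoxybenzoic acid turns the secondary carbinol of a 1,2-diol into the ketol without breaking the C1–C6 bond, which is why it is preferred to an acetoxy-periodinane that can bind both hydroxyls of a cis glycol and fragment it; the tertiary C1–OH cannot be oxidised, the neutral medium avoids vinylogous ester elimination, and the unwanted C6 configuration is erased.

Step 14
Reactants: 17 enone
Product: 18 [(1S,2R,5R,6S)-6-acetoxy-5-(benzoyloxy)-1,2-dihydroxycyclohex-3-en-1-yl]methyl benzoate (target; 1S,2S,3R,6R in route numbering)
Conditions: Me4NBH(OAc)3 (5 equiv), MeCN/AcOH (1:1), −30 °C; aq. KNaC4H4O6/NaHCO3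
Reagents that add atoms: none
Why: In this hydroxyl-directed reduction of Evans–Saksena type, as known for hydroxy ketones, the C1 hydroxyl displaces an acetate from boron and the tethered B–H bond reaches the adjacent C6 carbonyl carbon only from the face of that hydroxyl (five-membered transition state, hence 1,2-addition), placing the new C6–OH on the opposite face (6R, trans C1/C6 diol), while the free reagent is too weak at this temperature to reduce enone or esters on its own.

## Compound list

1 | buta-1,3-diene | C=CC=C | starting material
2 | methyl propiolate | C#CC(=O)OC | starting material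
3 | methyl cyclohexa-1,4-diene-1-carboxylate | COC(=O)C1=CCC=CC1 | intermediate
4 | cyclohexa-1,4-dien-1-ylmethanol | OCC1=CCC=CC1 | intermediate
5 | [(1R,6R)-7-oxabicyclo[4.1.0]hept-3-en-1-yl]methanol | OC[C@]12CC=CC[C@H]1O2 | intermediate
6 | (1S,6R)-6-hydroxy-6-(hydroxymethyl)cyclohex-3-en-1-yl acetate | CC(=O)O[C@H]1CC=CC[C@@]1(O)CO | intermediate
7 | benzoyl chloride | O=C(Cl)c1ccccc1 | starting material
8 | [(1R,6S)-6-acetoxy-1-hydroxycyclohex-3-en-1-yl]methyl benzoate | CC(=O)O[C@H]1CC=CC[C@@]1(O)COC(=O)c1ccccc1 | intermediate
9 | [(1R,2S,4R,5R)-2-acetoxy-4,5-dibromo-1-hydroxycyclohexyl]methyl benzoate | CC(=O)O[C@H]1C[C@@H](Br)[C@H](Br)C[C@@]1(O)COC(=O)c1ccccc1 | intermediate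
10 | [(1R,2S,5R)-2-acetoxy-5-bromo-1-hydroxycyclohex-3-en-1-yl]methyl benzoate (allylic monobromide, not isolated) | CC(=O)O[C@H]1C=C[C@H](Br)C[C@@]1(O)COC(=O)c1ccccc1 | intermediate
11 | [(1R,6S)-6-acetoxy-1-hydroxycyclohexa-2,4-dien-1-yl]methyl benzoate | CC(=O)O[C@H]1C=CC=C[C@@]1(O)COC(=O)c1ccccc1 | intermediate
12 | [(1S,4R,7R,8S)-8-acetoxy-7-hydroxy-2,3-dioxabicyclo[2.2.2]oct-5-en-7-yl]methyl benzoate | CC(=O)O[C@H]1[C@H]2C=C[C@H](OO2)[C@@]1(O)COC(=O)c1ccccc1 | intermediate
13 | [(1S,2S,5R,6S)-6-acetoxy-1,2,5-trihydroxycyclohex-3-en-1-yl]methyl benzoate | CC(=O)O[C@H]1[C@H](O)C=C[C@H](O)[C@@]1(O)COC(=O)c1ccccc1 | intermediate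
14 | O1,O6-isopropylidene acetal of 13 (C3–OH free) | CC(=O)O[C@H]1[C@H](O)C=C[C@H](OC(C)(C)O2)[C@@]12COC(=O)c1ccccc1 | intermediate
15 | O1,O6-isopropylidene acetal, C3 benzoate | CC(=O)O[C@H]1[C@H](OC(=O)c2ccccc2)C=C[C@H](OC(C)(C)O2)[C@@]12COC(=O)c1ccccc1 | intermediate
16 | [(1S,2S,5R,6S)-6-acetoxy-5-(benzoyloxy)-1,2-dihydroxycyclohex-3-en-1-yl]methyl benzoate | CC(=O)O[C@H]1[C@H](OC(=O)c2ccccc2)C=C[C@H](O)[C@@]1(O)COC(=O)c1ccccc1 | intermediate
17 | [(1R,5R,6S)-6-acetoxy-5-(benzoyloxy)-1-hydroxy-2-oxocyclohex-3-en-1-yl]methyl benzoate | CC(=O)O[C@H]1[C@H](OC(=O)c2ccccc2)C=CC(=O)[C@@]1(O)COC(=O)c1ccccc1 | intermediate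
18 | [(1S,2R,5R,6S)-6-acetoxy-5-(benzoyloxy)-1,2-dihydroxycyclohex-3-en-1-yl]methyl benzoate (CNP0160999.2) | CC(=O)O[C@H]1[C@H](OC(=O)c2ccccc2)C=C[C@@H](O)[C@@]1(O)COC(=O)c1ccccc1 | target

## Step count

Total step count: 14.
Longest linear sequence: 14 steps, from 1 and 2 to 18. Benzoyl chloride 7 enters twice as a bought reagent.

## Steps most likely to fail

**Step 4.**
- What may go wrong: part of the acetate attack may leak to the quaternary C1, which lowers the enantiopurity. The acetyl group may also wander from O2 to the primary O7, or be lost by titanium-alkoxide transesterification.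
- Fallback: the incoming carboxylate is treated only as an oxygen source, and the acyl pattern is rebuilt from reactivity differences. It sets out from 6, taken crude wherever its acetyl group sits.
- K2CO3 in MeOH removes the acetyl group and gives the triol (1R,2S)-1-(hydroxymethyl)cyclohex-4-ene-1,2-diol F1.
- Benzoyl chloride 7 with 2,4,6-collidine in CH2Cl2 at −40 °C should acylate only the primary hydroxyl, giving [(1R,6S)-1,6-dihydroxycyclohex-3-en-1-yl]methyl benzoate F2.
- Ac2O in pyridine then acetylates the secondary C2–OH. The tertiary hydroxyl is inert without an acyl-transfer catalyst. The route is rejoined at 8.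
- The polar compounds F1 and F2 also offer a chance of enantiomeric enrichment by recrystallisation.

**Step 8.**
- What may go wrong: the ene reaction may compete by abstraction of the C2 hydrogen, which lies on the attacked face. Facial discrimination may be incomplete, or the bicyclic peroxide may rearrange before it is reduced.
- Fallback: the two oxygens are delivered one after the other instead of together. It sets out from 11.
- Hydroxyl-directed epoxidation with VO(acac)2 (cat.) and t-BuOOH in CH2Cl2 at 0 °C should oxidise only the C5=C6 alkene, which is allylic to C1–OH, on the hydroxyl face. This gives the C5/C6 vinyl epoxide of 11 (C3=C4 retained) F3.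
- Pd(PPh3)4 (cat.) and benzoic acid in THF at 0 °C then ionise the allylic C5–O bond with inversion. Benzoate attacks the allyl terminus C3 anti to palladium (Tsuji–Trost type 1,4-opening of a cyclic vinyl epoxide).
- The net result is cis delivery of C6–OH and C3–OBz. The route is rejoined at 16, bypassing 12 to 15.

**Step 14.**
- What may go wrong: ligand exchange at the hindered tertiary hydroxyl may be slow, so that undirected hydride delivery (return to the cis diol) or conjugate reduction competes.
- Fallback: C6 is inverted by substitution instead of by oxidation and reduction. It sets out from 16.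
- A Mitsunobu reaction (PPh3, diisopropyl azodicarboxylate, chloroacetic acid, toluene, 0 °C to rt) should displace the activated allylic C6 oxygen with inversion. The cis C1 hydroxyl cannot close an epoxide because it lies on the side of the leaving group. The product is the C6 chloroacetate of the target F4.
- Thiourea with NaHCO3 in EtOH removes the chloroacetyl group selectively in the presence of the acetate and benzoates. The route is rejoined at 18, bypassing 17.

## Further compounds

F1 | step 4 | (1R,2S)-1-(hydroxymethyl)cyclohex-4-ene-1,2-diol | O[C@H]1CC=CC[C@@]1(O)CO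
F2 | step 4 | [(1R,6S)-1,6-dihydroxycyclohex-3-en-1-yl]methyl benzoate | O[C@H]1CC=CC[C@@]1(O)COC(=O)c1ccccc1
F3 | step 8 | C5/C6 vinyl epoxide of 11 (oxirane on the C1–OH face, C3=C4 retained) | CC(=O)O[C@H]1C=C[C@@H]2O[C@@H]2[C@@]1(O)COC(=O)c1ccccc1
F4 | step 14 | C6 chloroacetate of the target (C6 inverted relative to 16) | CC(=O)O[C@H]1[C@H](OC(=O)c2ccccc2)C=C[C@@H](OC(=O)CCl)[C@@]1(O)COC(=O)c1ccccc1
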